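The isoflavone is disconnected at two bonds of ring C: C3–C1' and O1–C2. C3 is the α-carbon of an ortho-hydroxyaryl enaminone, which should be the first species to give up an electron at an anode, and C1' is the ring B carbon para to O4' and ortho to O2', the most nucleophilic position of a resorcinol. A single electrolysis should therefore join C3 to C1' and let a ring A phenol displace dimethylamine at C2, closing the pyranone. The precursor is the symmetric 2,6-dihydroxy-4-prenyloxyphenyl dimethylamino-enone, in which either phenol closes to the same chromone and the other becomes the 5-OH; its partner is resorcinol capped as its bis-silyl ether.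

Key step: step 4

Remark: the target has no stereogenic element; the only defined geometry in the route is the E double bond of the enaminone, and the two in-flask intermediates of the key step are transient racemic species written without descriptors. "Prenyl" means 3-methylbut-2-en-1-yl throughout.

Step 1
Reactants: 1 2,4,6-trihydroxyacetophenone; 2 prenyl bromide
Product: 3 1-[2,6-dihydroxy-4-(prenyloxy)phenyl]ethan-1-one
Conditions: 2 (1.05 equiv), K2CO3 (1.1 equiv), acetone, 40 °C
Reagents that add atoms: prenyl bromide 2, CC(C)=CCBr
Why: Williamson ether synthesis, in which the 4-OH is the only phenol not hydrogen-bonded to the ketone and the most acidic, so one equivalent of weak base in acetone should alkylate it on oxygen by SN2 attack on the primary allylic bromide and leave both ortho phenols free.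

Step 2
Reactants: 3 1-[2,6-dihydroxy-4-(prenyloxy)phenyl]ethan-1-one; 4 N,N-dimethylformamide dimethyl acetal
Product: 5 (E)-1-[2,6-dihydroxy-4-(prenyloxy)phenyl]-3-(dimethylamino)prop-2-en-1-one
Conditions: 4 (1.5 equiv), toluene, 70 °C; evaporation and crystallisation without acid
Reagents that add atoms: N,N-dimethylformamide dimethyl acetal 4, COC(OC)N(C)C
Why: Amide acetal condensation of a methyl ketone (enaminone formation), in which the ketone enolate adds to the methoxyiminium ion formed from 4 and loss of methanol gives the thermodynamically preferred E push-pull alkene, its carbonyl chelated by an ortho phenol.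

Step 3
Reactants: 6 resorcinol; 7 tert-butyldimethylsilyl chloride
Product: 8 1,3-bis(tert-butyldimethylsilyloxy)benzene
Conditions: 7 (2.3 equiv), imidazole (3 equiv), DMF, rt
Reagents that add atoms: tert-butyldimethylsilyl chloride 7, CC(C)(C)[Si](C)(C)Cl
Why: Imidazole-promoted silylation of both phenols, a routine silyl ether formation that keeps the future ring B from being a free phenol at the anode while leaving C4 strongly activated.

Step 4
Reactants: 5 (E)-1-[2,6-dihydroxy-4-(prenyloxy)phenyl]-3-(dimethylamino)prop-2-en-1-one; 8 1,3-bis(tert-butyldimethylsilyloxy)benzene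
Product: 11 3-[2,4-bis(tert-butyldimethylsilyloxy)phenyl]-5-hydroxy-7-(prenyloxy)chromen-4-one (bis-silylated isoflavone), via C3-arylated iminium ion 9 (not isolated), via 2-(dimethylamino)chroman-4-one aminal 10 (not isolated)
Conditions: undivided cell, graphite anode, platinum cathode, controlled potential at the onset of the enaminone wave (set by cyclic voltammetry of 5 and 8 beforehand), 8 (3 equiv), nBu4NBF4 (0.1 M), MeCN/HFIP 4:1, rt, N2, about 2.2 F/mol
Reagents that add atoms: none
Why: Proposed new method: one-electron oxidation of 5, the partner expected to be oxidised first, at the carbon anode should give a radical cation with spin density on C3; C4 of arene 8 (para to one silyloxy group, ortho to the other) bonds to it, and loss of a second electron and a proton restores ring B and leaves the C3-arylated iminium ion 9. A ring A phenol then adds to the iminium carbon C2 in a 6-exo-trig closure (the C=N bond lies outside the new ring) to give aminal 10, which expels dimethylamine and loses H3 to form the pyranone of ring C, while the protons are reduced to hydrogen at the cathode. The closest known reaction types are the oxidative and electrochemical C3-functionalising chromone annulations of ortho-hydroxyaryl enaminones with halogen, sulfur or selenium partners and the anodic alpha-arylation of enamine radical cations by electron-rich arenes; an arene C–H partner has not been shown in this annulation. The step needs chemoselective oxidation of the enaminone in the presence of the prenyl alkene, the silyl aryl ethers, the free phenols and the product, which its low oxidation potential and the controlled potential should secure, with hexafluoroisopropanol stabilising the radical cation and holding the released amine in protonated or hydrogen-bonded form so that it is not oxidised. It also needs attack through the correct arene carbon, secured by the two oxygens of 8, which jointly activate C4 (equivalent to C6) and bury C2 between two silyl groups. No stereocenter survives, since C2 and C3 of 10 become sp2, and the symmetry of ring A makes the choice of phenol immaterial.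

Step 5
Reactants: 11 3-[2,4-bis(tert-butyldimethylsilyloxy)phenyl]-5-hydroxy-7-(prenyloxy)chromen-4-one
Product: 12 3-(2,4-dihydroxyphenyl)-5-hydroxy-7-(prenyloxy)chromen-4-one (target)
Conditions: Bu4NF (2.5 equiv), AcOH (2.5 equiv), THF, 0 °C
Reagents that add atoms: none
Why: Fluoride-mediated desilylation of aryl silyl ethers, buffered with acetic acid so that each phenoxide is protonated as it forms and the base-sensitive pyranone, the 2'-hydroxyl next to C2 and the prenyl ether should be left untouched.

Compound list
1 | 2,4,6-trihydroxyacetophenone | CC(=O)c1c(O)cc(O)cc1O | starting material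
2 | prenyl bromide (1-bromo-3-methylbut-2-ene) | CC(C)=CCBr | starting material
3 | 1-[2,6-dihydroxy-4-(prenyloxy)phenyl]ethan-1-one | CC(=O)c1c(O)cc(OCC=C(C)C)cc1O | intermediate
4 | N,N-dimethylformamide dimethyl acetal | COC(OC)N(C)C | starting material
5 | (E)-1-[2,6-dihydroxy-4-(prenyloxy)phenyl]-3-(dimethylamino)prop-2-en-1-one | CN(C)/C=C/C(=O)c1c(O)cc(OCC=C(C)C)cc1O | intermediate
6 | resorcinol (benzene-1,3-diol) | Oc1cccc(O)c1 | starting material
7 | tert-butyldimethylsilyl chloride | CC(C)(C)[Si](C)(C)Cl | starting material
8 | 1,3-bis(tert-butyldimethylsilyloxy)benzene | CC(C)(C)[Si](C)(C)Oc1cccc(O[Si](C)(C)C(C)(C)C)c1 | intermediate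
9 | C3-arylated iminium ion: {2-[2,4-bis(tert-butyldimethylsilyloxy)phenyl]-3-[2,6-dihydroxy-4-(prenyloxy)phenyl]-3-oxopropylidene}dimethylammonium tetrafluoroborate, racemic, not isolated | C[N+](C)=CC(C(=O)c1c(O)cc(OCC=C(C)C)cc1O)c1ccc(O[Si](C)(C)C(C)(C)C)cc1O[Si](C)(C)C(C)(C)C.F[B-](F)(F)F | intermediate
10 | 3-[2,4-bis(tert-butyldimethylsilyloxy)phenyl]-2-(dimethylamino)-5-hydroxy-7-(prenyloxy)chroman-4-one, racemic diastereomer mixture, not isolated | CN(C)C1Oc2cc(OCC=C(C)C)cc(O)c2C(=O)C1c1ccc(O[Si](C)(C)C(C)(C)C)cc1O[Si](C)(C)C(C)(C)C | intermediate
11 | 3-[2,4-bis(tert-butyldimethylsilyloxy)phenyl]-5-hydroxy-7-(prenyloxy)chromen-4-one | CC(C)=CCOc1cc(O)c2c(=O)c(-c3ccc(O[Si](C)(C)C(C)(C)C)cc3O[Si](C)(C)C(C)(C)C)coc2c1 | intermediate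
12 | 3-(2,4-dihydroxyphenyl)-5-hydroxy-7-(prenyloxy)chromen-4-one | CC(C)=CCOc1cc(O)c2c(=O)c(-c3ccc(O)cc3O)coc2c1 | target

Total step count: 5. Longest linear sequence: 4 steps (steps 1, 2, 4, 5); step 3 is a one-step branch.

Steps most likely to fail

Step 4. The radical cation may be diverted into over-oxidation of the phenolic ring A, into self-coupling, or into closure of ring C before the arene has bonded to C3. The fallback uses known chemistry, sets out from 5 and 8 and returns at 11. Iodine and pyridine in CHCl3 at rt should convert 5, by C3-iodination and addition–elimination ring closure, into 5-hydroxy-3-iodo-7-(prenyloxy)chromen-4-one F1. In parallel, NBS in MeCN should brominate 8 para to one silyloxy group to give 4-bromo-1,3-bis(tert-butyldimethylsilyloxy)benzene F2. Miyaura borylation of F2 (B2pin2, Pd(dppf)Cl2, KOAc, dioxane, 80 °C) should give 2-[2,4-bis(tert-butyldimethylsilyloxy)phenyl]-4,4,5,5-tetramethyl-1,3,2-dioxaborolane F3. Suzuki–Miyaura coupling of F1 with F3 (Pd(dppf)Cl2, K3PO4, dioxane/H2O, 80 °C) then delivers 11. Any partial silyl loss in the coupling is harmless, because step 5 removes both groups.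

Step 2. Transfer of a methyl group from the amide acetal to a free phenol, or premature loss of dimethylamine with closure of ring C during isolation, may erode the precursor. The fallback sets out from 3 and returns at 5. Claisen formylation of 3 with ethyl formate and NaH in THF, followed by mild acidic work-up, should give 2,5-dihydroxy-7-(prenyloxy)chroman-4-one F4 (the racemic cyclic hemiacetal of the β-keto aldehyde). Dimethylamine in ethanol at rt should then open the hemiacetal and condense to 5, with no methylating agent present.

Step 1. The phloroglucinol-type phenoxide is ambident, so C-prenylation of the ring and a second alkylation may compete with O-alkylation at the 4-position. The fallback sets out from 1 and returns at 3. Mitsunobu etherification of 1 with 3-methylbut-2-en-1-ol, PPh3 and diisopropyl azodicarboxylate in THF at 0 °C should alkylate the most acidic, non-chelated 4-OH on oxygen without generating a free phenoxide; it makes no new compound.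

Further compounds
F1 | step 4 | 5-hydroxy-3-iodo-7-(prenyloxy)chromen-4-one | CC(C)=CCOc1cc(O)c2c(=O)c(I)coc2c1
F2 | step 4 | 4-bromo-1,3-bis(tert-butyldimethylsilyloxy)benzene | CC(C)(C)[Si](C)(C)Oc1ccc(Br)c(O[Si](C)(C)C(C)(C)C)c1
F3 | step 4 | 2-[2,4-bis(tert-butyldimethylsilyloxy)phenyl]-4,4,5,5-tetramethyl-1,3,2-dioxaborolane | CC(C)(C)[Si](C)(C)Oc1ccc(B2OC(C)(C)C(C)(C)O2)c(O[Si](C)(C)C(C)(C)C)c1
F4 | step 2 | 2,5-dihydroxy-7-(prenyloxy)chroman-4-one (racemic hemiacetal) | CC(C)=CCOc1cc(O)c2C(=O)CC(O)Oc2c1
F0 | step 1 | none | none
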